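**Assumption:** The target has no stereocentre, so no asymmetric step is needed. Flavone numbering is used throughout (O1, C2, C3, C4, C4a, C5 to C8, C8a; ring B primed; side chain C1'' to C3'' counted from ring A).

**Plan**
- Cuts: the three phenolic O–H bonds go back to benzyl ethers, the C3''–OH bond to a prenyl alkene, and the C6–C1'' bond (retro-Claisen) to an O5–C3'' tertiary allyl ether. Ring C is cut at O1–C2 and C2–C3 to a ring A acetophenone and a ring B aldehyde.
- Forward: rings A and B are bought; ring C (the pyranone) closes by oxidative cyclisation of a chalcone. The C5 unit is attached to O5 as a tertiary propargyl ether, semi-reduced, shifted to C6, hydrated, and the benzyl groups are removed.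
- Enabling feature: O5 on ring A has only two ortho carbons, the ring-fusion carbon C4a (fully substituted, shared with ring C) and C6 (C–H). A [3,3] shift from O5 can therefore end only at C6, and C8 is not reached.
- Stereochemistry: none in the target; the sp3 C6 of the Claisen dienone is transient and the chalcone E geometry vanishes on ring closure.

Key step: step 8

**Step 1**
Reactants: 1 2,4,6-trihydroxyacetophenone; 2 benzyl bromide
Product: 3 2,4-bis(benzyloxy)-6-hydroxyacetophenone
Conditions: BnBr (2.1 equiv), K2CO3, DMF, rt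
Reagents that add atoms: benzyl bromide (2), BrCc1ccccc1
Why: Williamson etherification should take the 4-OH and one ortho OH, while the remaining ortho OH is held by a hydrogen bond to the acetyl carbonyl and stays free at this stoichiometry.

**Step 2**
Reactants: 4 2,4-dihydroxybenzaldehyde; 2 benzyl bromide
Product: 5 2,4-bis(benzyloxy)benzaldehyde
Conditions: BnBr (2.4 equiv), K2CO3, DMF, 70 °C
Reagents that add atoms: benzyl bromide (2), BrCc1ccccc1
Why: Williamson etherification of both phenols, with warming and excess halide to bring the chelated 2-OH to full conversion.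

**Step 3**
Reactants: 3 2,4-bis(benzyloxy)-6-hydroxyacetophenone; 5 2,4-bis(benzyloxy)benzaldehyde
Product: 6 (E)-1-[2,4-bis(benzyloxy)-6-hydroxyphenyl]-3-[2,4-bis(benzyloxy)phenyl]prop-2-en-1-one
Conditions: KOH (aq.), EtOH/THF, rt
Reagents that add atoms: none
Why: Claisen–Schmidt condensation of a methyl ketone with a non-enolisable aldehyde should give the conjugated E-enone, with benzyl ethers inert to hydroxide.

**Step 4**
Reactants: 6 (E)-1-[2,4-bis(benzyloxy)-6-hydroxyphenyl]-3-[2,4-bis(benzyloxy)phenyl]prop-2-en-1-one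
Product: 7 5,7-bis(benzyloxy)-2-[2,4-bis(benzyloxy)phenyl]-4H-chromen-4-one
Conditions: I2 (cat.), DMSO, 130 °C
Reagents that add atoms: none
Why: Iodine/DMSO oxidative cyclisation of a 2'-hydroxychalcone closes ring C by 6-endo addition of the free phenol oxygen to the enone β-carbon and dehydrogenates C2–C3, with DMSO as the terminal oxidant.

**Step 5**
Reactants: 7 5,7-bis(benzyloxy)-2-[2,4-bis(benzyloxy)phenyl]-4H-chromen-4-one
Product: 8 7-(benzyloxy)-2-[2,4-bis(benzyloxy)phenyl]-5-hydroxy-4H-chromen-4-one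
Conditions: BCl3 (1.1 equiv), CH2Cl2, −78 °C; then H2O
Reagents that add atoms: none
Why: Chelation-directed Lewis-acid ether cleavage, in which boron bridges the C4 carbonyl and O5 so that only the peri benzyl ether is cleaved at low temperature and the other three remain.

**Step 6**
Reactants: 8 7-(benzyloxy)-2-[2,4-bis(benzyloxy)phenyl]-5-hydroxy-4H-chromen-4-one; 9 2-methylbut-3-yn-2-ol
Product: 11 7-(benzyloxy)-2-[2,4-bis(benzyloxy)phenyl]-5-[(2-methylbut-3-yn-2-yl)oxy]-4H-chromen-4-one, via 2-methylbut-3-yn-2-yl trifluoroacetate 10 (not isolated)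
Conditions: 9, (CF3CO)2O, DBU, MeCN, −5 °C; then 8, DBU, CuCl2·2H2O (cat.), MeCN/THF, 0 °C → rt
Reagents that add atoms: 2-methylbut-3-yn-2-ol (9), C#CC(C)(C)O
Why: Copper-catalysed propargylic etherification of a phenol, in which DBU opens the O5–H···O=C4 chelate by deprotonation and the copper acetylide of the tertiary ester ionises to an electrophile that the only free oxygen, O5, captures at the tertiary carbon.

**Step 7**
Reactants: 11 7-(benzyloxy)-2-[2,4-bis(benzyloxy)phenyl]-5-[(2-methylbut-3-yn-2-yl)oxy]-4H-chromen-4-one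
Product: 12 7-(benzyloxy)-2-[2,4-bis(benzyloxy)phenyl]-5-[(2-methylbut-3-en-2-yl)oxy]-4H-chromen-4-one
Conditions: H2 (1 atm), Lindlar catalyst (Pd/CaCO3 poisoned with Pb(OAc)2), quinoline, EtOAc, rt
Reagents that add atoms: none
Why: Lindlar semi-hydrogenation should stop the terminal alkyne at the vinyl stage, and the poisoned catalyst touches neither the benzyl ethers nor the pyranone C2=C3 bond.

**Step 8**
Reactants: 12 7-(benzyloxy)-2-[2,4-bis(benzyloxy)phenyl]-5-[(2-methylbut-3-en-2-yl)oxy]-4H-chromen-4-one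
Product: 14 7-(benzyloxy)-2-[2,4-bis(benzyloxy)phenyl]-5-hydroxy-6-(3-methylbut-2-en-1-yl)-4H-chromen-4-one, via C6-prenyl ortho-dienone 13 (not isolated)
Conditions: PhNEt2, 130 °C, Ar
Reagents that add atoms: none
Why: A concerted, suprafacial [3,3]-sigmatropic shift through a chair-like six-membered transition state breaks the O5–C3'' bond and forms the C6–C1'' bond with allylic inversion, so the gem-dimethyl carbon ends up at the chain terminus; dienone 13 then tautomerises (C6–H to O5) to the phenol, which is locked in a hydrogen bond to the C4 carbonyl. The closest known reaction type is the thermal aromatic ortho-Claisen rearrangement of aryl 1,1-dimethylallyl ethers to ortho-prenyl phenols. No ring is closed, and the only new sp3 centre (C6 of 13) is erased on enolisation, so no stereocontrol is required. The selectivity needed is C6 over C8: O5 is flanked only by C4a, which is blocked as the ring fusion, and by C6, and C8 could be reached only by a second (Cope) shift of 13 that would build a quaternary carbon next to two ring substituents and should be outrun by the fast enolisation. The tertiary ether relieves strain on rearranging and should react at moderate temperature, and the amine solvent buffers traces of acid that could ionise the ether or close the product to a chroman.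

**Step 9**
Reactants: 14 7-(benzyloxy)-2-[2,4-bis(benzyloxy)phenyl]-5-hydroxy-6-(3-methylbut-2-en-1-yl)-4H-chromen-4-one
Product: 15 7-(benzyloxy)-2-[2,4-bis(benzyloxy)phenyl]-5-hydroxy-6-(3-hydroxy-3-methylbutyl)-4H-chromen-4-one
Conditions: Co(acac)2 (cat.), PhSiH3, O2 (1 atm), THF/i-PrOH, rt
Reagents that add atoms: dioxygen, O=O
Why: Mukaiyama hydration should deliver a hydrogen atom from a cobalt hydride to C2'' and trap the tertiary C3'' radical with O2, giving the Markovnikov alcohol by a radical path that generates no cation for the neighbouring 5-OH to capture and favours the electron-rich trisubstituted alkene over the pyranone double bond.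

**Step 10**
Reactants: 15 7-(benzyloxy)-2-[2,4-bis(benzyloxy)phenyl]-5-hydroxy-6-(3-hydroxy-3-methylbutyl)-4H-chromen-4-one
Product: 16 2-(2,4-dihydroxyphenyl)-5,7-dihydroxy-6-(3-hydroxy-3-methylbutyl)-4H-chromen-4-one (CNP0205133.0)
Conditions: H2 (1 atm), Pd/C, EtOAc/MeOH, rt
Reagents that add atoms: none
Why: Catalytic hydrogenolysis should remove the three benzyl ethers under neutral conditions, which spare the non-benzylic tertiary alcohol (prone to chroman formation or elimination under acid) and the flavone C2=C3 bond.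

**Compound list**
1 | 2,4,6-trihydroxyacetophenone | CC(=O)c1c(O)cc(O)cc1O | starting material
2 | benzyl bromide | BrCc1ccccc1 | starting material
3 | 2,4-bis(benzyloxy)-6-hydroxyacetophenone | CC(=O)c1c(O)cc(OCc2ccccc2)cc1OCc1ccccc1 | intermediate
4 | 2,4-dihydroxybenzaldehyde | O=Cc1ccc(O)cc1O | starting material
5 | 2,4-bis(benzyloxy)benzaldehyde | O=Cc1ccc(OCc2ccccc2)cc1OCc1ccccc1 | intermediate
6 | (E)-1-[2,4-bis(benzyloxy)-6-hydroxyphenyl]-3-[2,4-bis(benzyloxy)phenyl]prop-2-en-1-one | O=C(/C=C/c1ccc(OCc2ccccc2)cc1OCc1ccccc1)c1c(O)cc(OCc2ccccc2)cc1OCc1ccccc1 | intermediate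
7 | 5,7-bis(benzyloxy)-2-[2,4-bis(benzyloxy)phenyl]-4H-chromen-4-one | O=c1cc(-c2ccc(OCc3ccccc3)cc2OCc2ccccc2)oc2cc(OCc3ccccc3)cc(OCc3ccccc3)c12 | intermediate
8 | 7-(benzyloxy)-2-[2,4-bis(benzyloxy)phenyl]-5-hydroxy-4H-chromen-4-one | O=c1cc(-c2ccc(OCc3ccccc3)cc2OCc2ccccc2)oc2cc(OCc3ccccc3)cc(O)c12 | intermediate
9 | 2-methylbut-3-yn-2-ol | C#CC(C)(C)O | starting material
10 | 2-methylbut-3-yn-2-yl trifluoroacetate (formed in solution, not isolated) | C#CC(C)(C)OC(=O)C(F)(F)F | intermediate
11 | 7-(benzyloxy)-2-[2,4-bis(benzyloxy)phenyl]-5-[(2-methylbut-3-yn-2-yl)oxy]-4H-chromen-4-one | C#CC(C)(C)Oc1cc(OCc2ccccc2)cc2oc(-c3ccc(OCc4ccccc4)cc3OCc3ccccc3)cc(=O)c12 | intermediate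
12 | 7-(benzyloxy)-2-[2,4-bis(benzyloxy)phenyl]-5-[(2-methylbut-3-en-2-yl)oxy]-4H-chromen-4-one | C=CC(C)(C)Oc1cc(OCc2ccccc2)cc2oc(-c3ccc(OCc4ccccc4)cc3OCc3ccccc3)cc(=O)c12 | intermediate
13 | 7-(benzyloxy)-2-[2,4-bis(benzyloxy)phenyl]-6-(3-methylbut-2-en-1-yl)-4H-chromene-4,5(6H)-dione (racemic at C6, not isolated) | CC(C)=CCC1C(OCc3ccccc3)=CC2=C(C1=O)C(=O)C=C(O2)c1ccc(OCc2ccccc2)cc1OCc1ccccc1 | intermediate
14 | 7-(benzyloxy)-2-[2,4-bis(benzyloxy)phenyl]-5-hydroxy-6-(3-methylbut-2-en-1-yl)-4H-chromen-4-one | CC(C)=CCc1c(OCc2ccccc2)cc2oc(-c3ccc(OCc4ccccc4)cc3OCc3ccccc3)cc(=O)c2c1O | intermediate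
15 | 7-(benzyloxy)-2-[2,4-bis(benzyloxy)phenyl]-5-hydroxy-6-(3-hydroxy-3-methylbutyl)-4H-chromen-4-one | CC(C)(O)CCc1c(OCc2ccccc2)cc2oc(-c3ccc(OCc4ccccc4)cc3OCc3ccccc3)cc(=O)c2c1O | intermediate
16 | 2-(2,4-dihydroxyphenyl)-5,7-dihydroxy-6-(3-hydroxy-3-methylbutyl)-4H-chromen-4-one | CC(C)(O)CCc1c(O)cc2oc(-c3ccc(O)cc3O)cc(=O)c2c1O | target

**Total step count:** 10
**Longest linear sequence:** 9 steps (steps 1 and 3 to 10, from compound 1; step 2 is the side branch from compound 4).

**Steps most likely to fail**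

Step 6. The deprotonated 5-oxygen is peri to the carbonyl and a weak, hindered nucleophile, so O-alkylation may be slow while the tertiary propargylic ester is consumed by elimination to the enyne. The fallback sets out from compound 8 and keeps the O5-to-C6 shift but uses an unhindered primary electrophile. Allyl bromide with K2CO3 in DMF should give 5-(allyloxy)-7-(benzyloxy)-2-[2,4-bis(benzyloxy)phenyl]-4H-chromen-4-one F1. Heating with Eu(fod)3 (cat.) in CHCl3 should move the allyl group to C6 and give 6-allyl-7-(benzyloxy)-2-[2,4-bis(benzyloxy)phenyl]-5-hydroxy-4H-chromen-4-one F2. Cross-metathesis of F2 with 2-methylbut-2-ene and the second-generation Grubbs catalyst in CH2Cl2 at 40 °C should then install the two methyl groups. The route is rejoined at compound 14.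

Step 8. Heterolysis of the tertiary allyl–oxygen bond may compete with the concerted shift, leading to loss of isoprene and return of the 5-phenol or to out-of-register recombination, and the new ortho-prenyl phenol may close to a chroman. The fallback sets out from compound 8 and forms the C6–C1'' bond by cross-coupling instead. Iodination with benzyltrimethylammonium dichloroiodate and CaCO3 in CH2Cl2/MeOH, which is regioselective for C6 in 5-hydroxy-7-alkoxyflavones, should give 7-(benzyloxy)-2-[2,4-bis(benzyloxy)phenyl]-5-hydroxy-6-iodo-4H-chromen-4-one F3. Sonogashira coupling of F3 with compound 9 (PdCl2(PPh3)2, CuI, Et3N, DMF, rt) should give 7-(benzyloxy)-2-[2,4-bis(benzyloxy)phenyl]-5-hydroxy-6-(3-hydroxy-3-methylbut-1-yn-1-yl)-4H-chromen-4-one F4; the chelated 5-OH and the mild temperature should hold back furan closure. Hydrogenation of F4 over Pd/C saturates the alkyne and removes the three benzyl groups in one operation. The route is rejoined at compound 16.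

Step 9. Hydrogen-atom transfer to the pyranone C2=C3 bond, plain reduction of the alkene without oxygen capture, or a stalled peroxide stage may erode the hydration. The fallback sets out from compound 14 and switches to ionic Markovnikov hydration with the 5-oxygen masked. Ac2O, pyridine and DMAP should give 7-(benzyloxy)-2-[2,4-bis(benzyloxy)phenyl]-6-(3-methylbut-2-en-1-yl)-4-oxo-4H-chromen-5-yl acetate F5, in which O5 can no longer attack the mercurinium ion. Oxymercuration–demercuration (Hg(OAc)2, THF/H2O; then NaBH4, NaOH, 0 °C) should give 7-(benzyloxy)-2-[2,4-bis(benzyloxy)phenyl]-6-(3-hydroxy-3-methylbutyl)-4-oxo-4H-chromen-5-yl acetate F6. K2CO3 in MeOH then removes the acetate. The route is rejoined at compound 15.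

**Further compounds**
F1 | step 6 | 5-(allyloxy)-7-(benzyloxy)-2-[2,4-bis(benzyloxy)phenyl]-4H-chromen-4-one | C=CCOc1cc(OCc2ccccc2)cc2oc(-c3ccc(OCc4ccccc4)cc3OCc3ccccc3)cc(=O)c12
F2 | step 6 | 6-allyl-7-(benzyloxy)-2-[2,4-bis(benzyloxy)phenyl]-5-hydroxy-4H-chromen-4-one | C=CCc1c(OCc2ccccc2)cc2oc(-c3ccc(OCc4ccccc4)cc3OCc3ccccc3)cc(=O)c2c1O
F3 | step 8 | 7-(benzyloxy)-2-[2,4-bis(benzyloxy)phenyl]-5-hydroxy-6-iodo-4H-chromen-4-one | Oc1c(I)c(OCc2ccccc2)cc2oc(-c3ccc(OCc4ccccc4)cc3OCc3ccccc3)cc(=O)c12
F4 | step 8 | 7-(benzyloxy)-2-[2,4-bis(benzyloxy)phenyl]-5-hydroxy-6-(3-hydroxy-3-methylbut-1-yn-1-yl)-4H-chromen-4-one | CC(C)(O)C#Cc1c(OCc2ccccc2)cc2oc(-c3ccc(OCc4ccccc4)cc3OCc3ccccc3)cc(=O)c2c1O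
F5 | step 9 | 7-(benzyloxy)-2-[2,4-bis(benzyloxy)phenyl]-6-(3-methylbut-2-en-1-yl)-4-oxo-4H-chromen-5-yl acetate | CC(C)=CCc1c(OCc2ccccc2)cc2oc(-c3ccc(OCc4ccccc4)cc3OCc3ccccc3)cc(=O)c2c1OC(C)=O
F6 | step 9 | 7-(benzyloxy)-2-[2,4-bis(benzyloxy)phenyl]-6-(3-hydroxy-3-methylbutyl)-4-oxo-4H-chromen-5-yl acetate | CC(C)(O)CCc1c(OCc2ccccc2)cc2oc(-c3ccc(OCc4ccccc4)cc3OCc3ccccc3)cc(=O)c2c1OC(C)=O
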